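**Retrosynthetic overview**

1. The target is 6α,8α-dihydroxy-labd-13E-en-18-oic acid in which C15 is the exocyclic (Z)-ylidene carbon of a 4-methylbutenolide. The plan rests on two features: ring B (C5–C10, C17 on C8, oxygen on C9 as a handle) is the ring of (R)-carvone with C5 as its stereocentre, and the quaternary C4 with C19 (β-methyl) and C18 (α-carboxyl) is its isopropenyl group, so ring A needs only C1–C3 and the C3–C4 bond.
2. Disconnections, backwards: butenolide by coupling–lactonisation of a C15 alkyne with (Z)-3-iodobut-2-enoic acid; C13=C14 by carboalumination of a C13 alkyne; C8–OH by Markovnikov hydration of the C7=C8 alkene; C6–O and C9–H by 1,4-hydrolactonisation of the C6–C9 diene with the C18 acid; C9–C11 by Negishi coupling of the C9 dienyl triflate; C3–C4 by intramolecular ester-enolate alkylation; C10 by two anti-alkylations of carvone.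
3. Ring order: ring B is bought; ring A is closed in step 9; the 18,6-lactone (a temporary ring that protects 6-OH and CO2H) is closed in step 12 and opened in step 17; the butenolide ring is made last.
4. Design choices: the ester is tert-butyl so that the acid of step 12 frees the carboxyl; C6–O is delivered from the C18 carboxyl because hydroboration of the diene would put boron on the allylic C7; C8–OH is made by a radical hydration so that no acid-reversible C8–O bond is formed.

Key step: step 9

Remark: labdane numbering is used for all intermediates. The hydroboration of step 1 is not face-selective, so compounds 2–5, 7, 8 and 10–16 are taken as epimer mixtures at the future C4 (2 and 3 also at the carbinol carbon, 8 at C10). Their SMILES leave these centres open, and all converge at the planar enolate of step 9.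

**Route**

Step 1
Reactants: 1 (R)-(−)-carvone
Product: 3 (5R)-5-(1-hydroxypropan-2-yl)-2-methylcyclohex-2-en-1-ol, via bis-boron adduct 2 (not isolated)
Conditions: 9-BBN (2.3 equiv), THF, 0 °C → rt; then NaOH, H2O2, 0 °C → rt
Reagents that add atoms: hydrogen peroxide, OO
Why: Hydroboration–oxidation places boron anti-Markovnikov on the 1,1-disubstituted isopropenyl group while 9-BBN also reduces the enone carbonyl 1,2, which is accepted because step 2 re-oxidises it; the trisubstituted ring alkene is left and the new stereocentres need no control.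

Step 2
Reactants: 3 diol
Product: 4 2-[(1R)-4-methyl-5-oxocyclohex-3-en-1-yl]propanoic acid
Conditions: CrO3, H2SO4, acetone, 0 °C
Reagents that add atoms: water, O
Why: Jones oxidation returns the allylic alcohol to the enone and takes the primary alcohol through the aldehyde hydrate to the acid in one operation.

Step 3
Reactants: 4 keto acid
Product: 5 tert-butyl 2-[(1R)-4-methyl-5-oxocyclohex-3-en-1-yl]propanoate
Conditions: Cl3CC(=NH)OtBu, BF3·OEt2 (cat.), CH2Cl2/cyclohexane, rt
Reagents that add atoms: tert-butyl 2,2,2-trichloroacetimidate, CC(C)(C)OC(=N)C(Cl)(Cl)Cl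
Why: Acid-catalysed O-alkylation of the carboxylic acid by the trichloroacetimidate gives a tert-butyl ester that resists the amide bases at its carbonyl and is removed by the acid of step 12.

Step 4
Reactants: 5 keto ester; 6 iodomethane
Product: 8 tert-butyl 2-[(1R)-4,6-dimethyl-5-oxocyclohex-3-en-1-yl]propanoate, via lithium dienolate 7 (not isolated)
Conditions: LiN(iPr)2, THF, −78 °C; MeI, −78 → −20 °C
Reagents that add atoms: iodomethane (compound 6), CI
Why: Kinetic α′-deprotonation of the enone (its α′-hydrogens are far more acidic than the ester α-hydrogen) and enolate methylation; the C10 epimers converge in step 5.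

Step 5
Reactants: 8 methyl ketone; 9 allyl bromide
Product: 11 tert-butyl 2-[(1S,6S)-4,6-dimethyl-5-oxo-6-(prop-2-en-1-yl)cyclohex-3-en-1-yl]propanoate, via lithium enolate 10 (not isolated)
Conditions: LiN(iPr)2, THF, −78 → −20 °C; allyl bromide, DMPU, −78 °C → rt
Reagents that add atoms: allyl bromide (compound 9), C=CCBr
Why: Enolate alkylation in which the fully substituted α′-enolate is allylated on the face anti to the adjacent C5 substituent (the established sequential anti-alkylation of carvone), which sets C10 with the methyl cis and the three-carbon chain trans to the C5 side chain.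

Step 6
Reactants: 11 allyl ketone
Product: 13 tert-butyl 2-[(1S,6S)-6-(3-hydroxypropyl)-4,6-dimethyl-5-oxocyclohex-3-en-1-yl]propanoate, via alkyldisiamylborane 12 (not isolated)
Conditions: Sia2BH (from BH3·SMe2 and 2-methylbut-2-ene), THF, −10 → 0 °C; then H2O2, pH 7 phosphate buffer, 0 °C → rt
Reagents that add atoms: hydrogen peroxide, OO
Why: Hydroboration–oxidation in which disiamylborane adds to the monosubstituted terminal alkene within minutes, much faster than it reduces the hindered conjugated ketone or touches the trisubstituted alkene, and buffered peroxide avoids epoxidation of the enone.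

Step 7
Reactants: 13 primary alcohol
Product: 14 tert-butyl 2-[(1S,6S)-6-(3-iodopropyl)-4,6-dimethyl-5-oxocyclohex-3-en-1-yl]propanoate
Conditions: I2, PPh3, imidazole, CH2Cl2, 0 °C → rt
Reagents that add atoms: iodine, II
Why: Appel-type iodination in which iodide displaces the oxyphosphonium of the primary alcohol by SN2.

Step 8
Reactants: 14 iodo enone
Product: 15 tert-butyl 2-[(1S,6S)-5-[(tert-butyldimethylsilyl)oxy]-6-(3-iodopropyl)-4,6-dimethylcyclohexa-2,4-dien-1-yl]propanoate
Conditions: TBSOTf, Et3N, CH2Cl2, 0 °C → rt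
Reagents that add atoms: tert-butyldimethylsilyl trifluoromethanesulfonate, CC(C)(C)[Si](C)(C)OS(=O)(=O)C(F)(F)F
Why: Silyl enol ether formation in which, with the α′ position quaternary, O-silylation and γ-deprotonation at C6 give the extended silyl dienol ether; this removes the acidic γ-hydrogens of the enone before the base of step 9 and keeps C9 as a handle.

Step 9
Reactants: 15 iodopropyl silyl dienol ether
Product: 17 tert-butyl 9-[(tert-butyldimethylsilyl)oxy]-11,12,13,14,15,16-hexanorlabda-6,8-dien-18-oate, via lithium ester enolate 16 (not isolated)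
Conditions: LiN(iPr)2, THF, −78 °C; then DMPU, −78 → 0 °C
Reagents that add atoms: none
Why: LiN(iPr)2 removes the only acidic hydrogen, C4–H of the ester, to give the planar ester enolate 16 (so both C4 epimers of 15 converge), and C4 displaces the primary iodide at C3 in an intramolecular SN2 reaction. The closest known reaction type is the intramolecular ester-enolate alkylation that makes an α-quaternary cycloalkanecarboxylate. Ring A is closed in the 6-exo-tet mode through a chair-like transition state in which the C10–C1–C2–C3 tether holds C3 anti to C6. The new stereocentre C4 is controlled by allylic 1,3-strain in the enolate: C5–H lies near the enolate plane beside the enolate oxygen substituent, which places the enolate carbon (C18) outside and equatorial (α) and forces the methyl (C19) inside and axial (β). The step needs C-alkylation at C4 only, which is secured because the enone is masked as the silyl dienol ether (no other acidic hydrogen) and O-alkylation would need an eight-membered ring.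

Step 10
Reactants: 17 silyl dienol ether
Product: 18 tert-butyl 9-(trifluoromethanesulfonyloxy)-11,12,13,14,15,16-hexanorlabda-6,8-dien-18-oate
Conditions: CsF, PhNTf2, DME, rt
Reagents that add atoms: N-phenylbis(trifluoromethanesulfonimide), O=S(=O)(N(c1ccccc1)S(=O)(=O)C(F)(F)F)C(F)(F)F
Why: Enol triflate formation from a silyl enol ether: fluoride cleaves the Si–O bond and the caesium dienolate is O-sulfonylated, so no strong base meets the ester.

Step 11
Reactants: 18 dienyl triflate; 19 (4-bromobut-1-yn-1-yl)trimethylsilane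
Product: 21 tert-butyl 14-(trimethylsilyl)-15,16-dinorlabda-6,8-dien-13-yn-18-oate, via alkylzinc bromide 20 (not isolated)
Conditions: Zn dust, I2 (cat.), DMA, 70 °C; then 18, Pd(OAc)2 (5 mol%), SPhos (10 mol%), THF/DMA, 50 °C
Reagents that add atoms: (4-bromobut-1-yn-1-yl)trimethylsilane (compound 19), C[Si](C)(C)C#CCCBr
Why: Negishi coupling in which zinc inserts into the primary bromide and the alkylzinc couples with the hindered alkenyl triflate under a bulky biarylphosphine that speeds oxidative addition and reductive elimination; the ester and the silyl alkyne are inert to the organozinc.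

Step 12
Reactants: 21 diene tert-butyl ester
Product: 23 14-(trimethylsilyl)-15,16-dinorlabd-7-en-13-yn-18,6α-olide, via diene acid 22 (not isolated)
Conditions: CF3CO2H/CH2Cl2 (1:4), 0 °C → rt
Reagents that add atoms: none
Why: Brønsted-acid hydrolactonisation of a 1,3-diene in the 1,4 sense: acidolysis of the tert-butyl ester gives acid 22, protonation of the diene at C9 on the α-face (anti to the axial C20 methyl) gives the C6–C7–C8 allyl cation, and the C18 carboxyl, held on the α-face beside C6, captures C6 in a 5-exo manner, which sets 9α-H and 6α-O.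

Step 13
Reactants: 23 alkene lactone
Product: 25 8α-hydroxy-14-(trimethylsilyl)-15,16-dinorlabd-13-yn-18,6α-olide, via tertiary hydroperoxide 24 (not isolated)
Conditions: Mn(dpm)3 (cat.), PhSiH3, O2 (1 atm), iPrOH/CH2Cl2, 0 °C → rt; then P(OEt)3
Reagents that add atoms: dioxygen, O=O
Why: Mukaiyama hydration (metal-hydride hydrogen-atom transfer): hydrogen adds to C7, the tertiary C8 radical takes up O2 on the α-face away from the 1,3-diaxial C20 methyl, and the phosphite reduces the hydroperoxide to the Markovnikov 8α-ol, while the silyl alkyne and lactone are untouched.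

Step 14
Reactants: 25 silyl alkyne
Product: 26 8α-hydroxy-15,16-dinorlabd-13-yn-18,6α-olide
Conditions: Bu4NF, THF, 0 °C
Reagents that add atoms: none
Why: Fluoride-induced protodesilylation of the alkynylsilane, which does not affect the hindered lactone or the tertiary alcohol at 0 °C.

Step 15
Reactants: 26 terminal alkyne
Product: 28 (13E)-8α-hydroxy-14-iodo-15-norlabd-13-en-18,6α-olide, via alkenylalane 27 (not isolated)
Conditions: AlMe3, Cp2ZrCl2 (25 mol%), H2O (1 equiv), CH2Cl2, −20 → 0 °C; then I2, THF, −30 → 0 °C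
Reagents that add atoms: trimethylaluminium, C[Al](C)C; iodine, II
Why: Zirconium-catalysed carboalumination (Negishi methylalumination) adds Me and Al syn with Al on the terminal carbon, and iodinolysis with retention gives the (13E)-2-methyl-1-iodoalkene; the tertiary hydroxyl is carried as its aluminium alkoxide and the lactone carbonyl is shielded by the quaternary C4.

Step 16
Reactants: 28 alkenyl iodide; 29 ethynyltrimethylsilane
Product: 30 (13E)-8α-hydroxy-14-[(trimethylsilyl)ethynyl]-15-norlabd-13-en-18,6α-olide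
Conditions: PdCl2(PPh3)2 (cat.), CuI (cat.), Et3N, THF, rt
Reagents that add atoms: ethynyltrimethylsilane (compound 29), C#C[Si](C)(C)C
Why: Sonogashira coupling of the alkenyl iodide with retention of the 13E geometry.

Step 17
Reactants: 30 silyl enyne lactone
Product: 31 (13E)-14-ethynyl-6α,8α-dihydroxy-15-norlabd-13-en-18-oic acid
Conditions: LiOH, THF/H2O, rt → 40 °C; then 1 M HCl to pH 4, 0 °C
Reagents that add atoms: lithium hydroxide, [Li+].[OH-]
Why: Saponification in which hydroxide removes the alkynyl silyl group and opens the strained trans-fused γ-lactone, releasing 6α-OH and the C18 acid before the base-sensitive ylidene butenolide exists; cold, careful acidification avoids relactonisation.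

Step 18
Reactants: 32 but-2-ynoic acid
Product: 33 (Z)-3-iodobut-2-enoic acid
Conditions: NaI, AcOH, 110 °C
Reagents that add atoms: sodium iodide, [Na+].[I-]
Why: Conjugate (anti) hydroiodination of the ynoic acid gives the (Z)-3-iodoalkenoic acid, in which iodine and carboxyl are cis.

Step 19
Reactants: 31 dihydroxy acid enyne; 33 (Z)-3-iodobut-2-enoic acid
Product: 35 target CNP0145461.1, via enynoic acid 34 (not isolated)
Conditions: Pd(PPh3)4 (5 mol%), CuI (10 mol%), Et3N, MeCN, rt
Reagents that add atoms: (Z)-3-iodobut-2-enoic acid (compound 33), C/C(I)=C/C(=O)O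
Why: Tandem Sonogashira coupling–lactonisation: coupling with retention gives the (Z)-enynoic acid 34, whose carboxylate adds anti across the metal-activated alkyne in the 5-exo-dig mode to give the (Z)-γ-ylidene butenolide, while the C18 acid and the two hydroxyls are spectators under Et3N.

**Compound list**

1 | (R)-(−)-carvone | CC1=CC[C@H](CC1=O)C(C)=C | starting material
2 | bis-boron adduct: O-(9-BBN) borinate of the reduced ketone with a B-alkyl-9-BBN on the former isopropenyl CH2 (epimer mixture) | CC1=CC[C@H](CC1OB2C3CCCC2CCC3)C(C)CB4C5CCCC4CCC5 | intermediate (not isolated)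
3 | (5R)-5-(1-hydroxypropan-2-yl)-2-methylcyclohex-2-en-1-ol (mixture at C1 and at the side-chain CH) | CC1=CC[C@H](CC1O)C(C)CO | intermediate
4 | 2-[(1R)-4-methyl-5-oxocyclohex-3-en-1-yl]propanoic acid (both epimers at the future C4) | CC1=CC[C@H](CC1=O)C(C)C(=O)O | intermediate
5 | tert-butyl 2-[(1R)-4-methyl-5-oxocyclohex-3-en-1-yl]propanoate | CC1=CC[C@H](CC1=O)C(C)C(=O)OC(C)(C)C | intermediate
6 | iodomethane | CI | starting material
7 | lithium α′-dienolate of 5 | CC1=CC[C@H](C=C1O[Li])C(C)C(=O)OC(C)(C)C | intermediate (not isolated)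
8 | tert-butyl 2-[(1R)-4,6-dimethyl-5-oxocyclohex-3-en-1-yl]propanoate (C6 epimers) | CC1=CC[C@H](C(C)C1=O)C(C)C(=O)OC(C)(C)C | intermediate
9 | allyl bromide | C=CCBr | starting material
10 | lithium enolate of 8 | CC1=CC[C@H](C(C)=C1O[Li])C(C)C(=O)OC(C)(C)C | intermediate (not isolated)
11 | tert-butyl 2-[(1S,6S)-4,6-dimethyl-5-oxo-6-(prop-2-en-1-yl)cyclohex-3-en-1-yl]propanoate (allyl trans, methyl cis to the propanoate-bearing substituent) | C=CC[C@]1(C)C(=O)C(C)=CC[C@H]1C(C)C(=O)OC(C)(C)C | intermediate
12 | bis(3-methylbutan-2-yl)borane adduct of 11 at the terminal carbon | CC(C)C(C)B(CCC[C@]1(C)C(=O)C(C)=CC[C@H]1C(C)C(=O)OC(C)(C)C)C(C)C(C)C | intermediate (not isolated)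
13 | tert-butyl 2-[(1S,6S)-6-(3-hydroxypropyl)-4,6-dimethyl-5-oxocyclohex-3-en-1-yl]propanoate | OCCC[C@]1(C)C(=O)C(C)=CC[C@H]1C(C)C(=O)OC(C)(C)C | intermediate
14 | tert-butyl 2-[(1S,6S)-6-(3-iodopropyl)-4,6-dimethyl-5-oxocyclohex-3-en-1-yl]propanoate | ICCC[C@]1(C)C(=O)C(C)=CC[C@H]1C(C)C(=O)OC(C)(C)C | intermediate
15 | key-step precursor: tert-butyl 2-[(1S,6S)-5-[(tert-butyldimethylsilyl)oxy]-6-(3-iodopropyl)-4,6-dimethylcyclohexa-2,4-dien-1-yl]propanoate | ICCC[C@]1(C)C(O[Si](C)(C)C(C)(C)C)=C(C)C=C[C@H]1C(C)C(=O)OC(C)(C)C | intermediate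
16 | lithium ester enolate of 15 (planar C4) | ICCC[C@]1(C)C(O[Si](C)(C)C(C)(C)C)=C(C)C=C[C@H]1C(C)=C(O[Li])OC(C)(C)C | intermediate (not isolated)
17 | key-step product: tert-butyl 9-[(tert-butyldimethylsilyl)oxy]-11,12,13,14,15,16-hexanorlabda-6,8-dien-18-oate (4α-CO2tBu, 4β-Me, 5α-H, 10β-Me) | CC1=C(O[Si](C)(C)C(C)(C)C)[C@@]2(C)CCC[C@@](C)(C(=O)OC(C)(C)C)[C@@H]2C=C1 | intermediate
18 | tert-butyl 9-(trifluoromethanesulfonyloxy)-11,12,13,14,15,16-hexanorlabda-6,8-dien-18-oate | CC1=C(OS(=O)(=O)C(F)(F)F)[C@@]2(C)CCC[C@@](C)(C(=O)OC(C)(C)C)[C@@H]2C=C1 | intermediate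
19 | (4-bromobut-1-yn-1-yl)trimethylsilane | C[Si](C)(C)C#CCCBr | starting material
20 | [4-(trimethylsilyl)but-3-yn-1-yl]zinc bromide | C[Si](C)(C)C#CCC[Zn]Br | intermediate (not isolated)
21 | tert-butyl 14-(trimethylsilyl)-15,16-dinorlabda-6,8-dien-13-yn-18-oate | CC1=C(CCC#C[Si](C)(C)C)[C@@]2(C)CCC[C@@](C)(C(=O)OC(C)(C)C)[C@@H]2C=C1 | intermediate
22 | 14-(trimethylsilyl)-15,16-dinorlabda-6,8-dien-13-yn-18-oic acid | CC1=C(CCC#C[Si](C)(C)C)[C@@]2(C)CCC[C@@](C)(C(=O)O)[C@@H]2C=C1 | intermediate (not isolated)
23 | 14-(trimethylsilyl)-15,16-dinorlabd-7-en-13-yn-18,6α-olide (9α-H) | C[Si](C)(C)C#CCC[C@@H]1[C@@]2(C)CCC[C@@]3(C)C(=O)O[C@@H](C=C1C)[C@H]23 | intermediate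
24 | 8α-hydroperoxy-14-(trimethylsilyl)-15,16-dinorlabd-13-yn-18,6α-olide | C[Si](C)(C)C#CCC[C@@H]1[C@@]2(C)CCC[C@@]3(C)C(=O)O[C@@H](C[C@@]1(C)OO)[C@H]23 | intermediate (not isolated)
25 | 8α-hydroxy-14-(trimethylsilyl)-15,16-dinorlabd-13-yn-18,6α-olide (8β-Me) | C[Si](C)(C)C#CCC[C@@H]1[C@@]2(C)CCC[C@@]3(C)C(=O)O[C@@H](C[C@@]1(C)O)[C@H]23 | intermediate
26 | 8α-hydroxy-15,16-dinorlabd-13-yn-18,6α-olide | C#CCC[C@@H]1[C@@]2(C)CCC[C@@]3(C)C(=O)O[C@@H](C[C@@]1(C)O)[C@H]23 | intermediate
27 | (13E)-14-(dimethylalumanyl) alkene with the 8-O-dimethylaluminium alkoxide | C/C(=C\[Al](C)C)CC[C@@H]1[C@@]2(C)CCC[C@@]3(C)C(=O)O[C@@H](C[C@@]1(C)O[Al](C)C)[C@H]23 | intermediate (not isolated)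
28 | (13E)-8α-hydroxy-14-iodo-15-norlabd-13-en-18,6α-olide | C/C(=C\I)CC[C@@H]1[C@@]2(C)CCC[C@@]3(C)C(=O)O[C@@H](C[C@@]1(C)O)[C@H]23 | intermediate
29 | ethynyltrimethylsilane | C#C[Si](C)(C)C | starting material
30 | (13E)-8α-hydroxy-14-[(trimethylsilyl)ethynyl]-15-norlabd-13-en-18,6α-olide | C/C(=C\C#C[Si](C)(C)C)CC[C@@H]1[C@@]2(C)CCC[C@@]3(C)C(=O)O[C@@H](C[C@@]1(C)O)[C@H]23 | intermediate
31 | (13E)-14-ethynyl-6α,8α-dihydroxy-15-norlabd-13-en-18-oic acid | C/C(=C\C#C)CC[C@@H]1[C@@]2(C)CCC[C@@](C)(C(=O)O)[C@@H]2[C@@H](O)C[C@@]1(C)O | intermediate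
32 | but-2-ynoic acid | CC#CC(=O)O | starting material
33 | (Z)-3-iodobut-2-enoic acid | C/C(I)=C/C(=O)O | intermediate
34 | (Z)-enynoic acid from coupling of 31 and 33 (carboxyl cis to the alkyne) | OC(=O)/C=C(/C)C#C/C=C(\C)CC[C@@H]1[C@@]2(C)CCC[C@@](C)(C(=O)O)[C@@H]2[C@@H](O)C[C@@]1(C)O | intermediate (not isolated)
35 | CNP0145461.1 | CC1=CC(=O)O/C1=C\C=C(/C)CC[C@@H]1[C@@]2(C)CCC[C@@](C)(C(=O)O)[C@@H]2[C@@H](O)C[C@@]1(C)O | target

**Step count and risks**

Total: 19 steps. Longest linear sequence: 18 steps (steps 1–17 and 19 from carvone); step 18 is a one-step side branch.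

Most likely to fail:

Step 12 (acid hydrolactonisation). What may go wrong: the allyl cation is not captured at C6 by the equatorial carboxyl quickly enough, so the diene is consumed by double-bond migration toward C5 or C11, by a C10-to-C9 methyl shift, or by attack of the pendant alkyne, and the C9 configuration or the skeleton is lost. The fallback sets out from 17 and comes back at 23; it puts the C6 oxygen in before the side chain and delivers the C9 hydrogen sigmatropically. Silyl dienol ether 17 is oxidised at the γ-carbon with mCPBA/NaHCO3 (vinylogous Rubottom oxidation on the α-face, opposite the two axial methyls) to tert-butyl 6α-hydroxy-9-oxo-hexanorlabd-7-en-18-oate F1. CF3CO2H removes the tert-butyl group and the γ-hydroxy acid is closed (EDC, DMAP if needed) to 9-oxo-hexanorlabd-7-en-18,6α-olide F2. The organocerium reagent made from [4-(trimethylsilyl)but-3-yn-1-yl]magnesium bromide F3 (from bromide 19 and Mg) and CeCl3 adds to the C9 ketone to give the tertiary allylic alcohol 9-hydroxy-14-(trimethylsilyl)-15,16-dinorlabd-7-en-13-yn-18,6α-olide F4. Pyridinium chlorochromate, (C5H5NH)[CrO3Cl], effects the oxidative 1,3-transposition to 7-oxo-14-(trimethylsilyl)-15,16-dinorlabd-8-en-13-yn-18,6α-olide F5. NaBH4/CeCl3 (Luche reduction, hydride from the α-face) gives 7β-hydroxy-14-(trimethylsilyl)-15,16-dinorlabd-8-en-13-yn-18,6α-olide F6. Mitsunobu displacement with 2-nitrobenzenesulfonylhydrazide (PPh3, diethyl azodicarboxylate) inverts C7, the sulfinate leaves, and the 7α-allylic diazene loses N2 with transfer of hydrogen to the α-face of C9 and shift of the double bond to C7–C8, which should give 23.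

Step 9 (key cyclisation). What may go wrong: deprotonation of the hindered ester α-hydrogen is slow, so the amide base attacks the primary iodide (elimination or substitution) before the enolate forms, and conversion to ring A is poor; a second concern is insufficient facial selectivity at C4. The fallback sets out from 8 and comes back at 17; it replaces displacement by conjugate addition, so no leaving group sits on C3 when the base is present. The enolate of 8 (LiN(iPr)2) is alkylated anti to the C5 substituent with 3-bromo-2-(phenylsulfonyl)prop-1-ene to give tert-butyl 2-[4,6-dimethyl-5-oxo-6-[2-(phenylsulfonyl)prop-2-en-1-yl]cyclohex-3-en-1-yl]propanoate F7. TBSOTf/Et3N gives its silyl dienol ether F8. The ester enolate (LiN(iPr)2 or KN(SiMe3)2, THF, −78 → 0 °C) adds to the vinyl sulfone at C3 in a 6-endo-trig Michael reaction under the same allylic-strain control, giving tert-butyl 9-[(tert-butyldimethylsilyl)oxy]-2-(phenylsulfonyl)-hexanorlabda-6,8-dien-18-oate F9. Reductive desulfonylation (Na(Hg), Na2HPO4, MeOH/THF, −20 °C) should give 17.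

Step 13 (radical hydration). What may go wrong: poor facial selectivity in the capture of O2 by the planar C8 radical, or hydrogen-atom transfer to the alkyne, giving the 8-epimer or over-reduced material. The fallback sets out from 23 and comes back at 25; it sets C8 by a concerted, stereospecific addition. Dihydroxylation of 23 (OsO4 cat., N-methylmorpholine N-oxide) from the open α-face gives 7α,8α-dihydroxy-14-(trimethylsilyl)-15,16-dinorlabd-13-yn-18,6α-olide F10. The secondary 7-hydroxyl alone is acylated (PhOC(S)Cl, DMAP, pyridine) to the 7-O-phenoxythiocarbonyl derivative F11. Barton–McCombie deoxygenation (Bu3SnH, AIBN, toluene, 80 °C) should give 25.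

Further compounds
F1 | step 12 | tert-butyl 6α-hydroxy-9-oxo-11,12,13,14,15,16-hexanorlabd-7-en-18-oate | O=C1C(C)=C[C@H](O)[C@H]2[C@](C)(C(=O)OC(C)(C)C)CCC[C@]12C
F2 | step 12 | 9-oxo-11,12,13,14,15,16-hexanorlabd-7-en-18,6α-olide | O=C1C(C)=C[C@@H]2OC(=O)[C@]3(C)CCC[C@@]1(C)[C@@H]23
F3 | step 12 | [4-(trimethylsilyl)but-3-yn-1-yl]magnesium bromide | C[Si](C)(C)C#CCC[Mg]Br
F4 | step 12 | 9-hydroxy-14-(trimethylsilyl)-15,16-dinorlabd-7-en-13-yn-18,6α-olide (C9 configuration open) | C[Si](C)(C)C#CCCC1(O)C(C)=C[C@@H]2OC(=O)[C@]3(C)CCC[C@@]1(C)[C@@H]23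
F5 | step 12 | 7-oxo-14-(trimethylsilyl)-15,16-dinorlabd-8-en-13-yn-18,6α-olide | C[Si](C)(C)C#CCCC1=C(C)C(=O)[C@@H]2OC(=O)[C@]3(C)CCC[C@@]1(C)[C@@H]23
F6 | step 12 | 7β-hydroxy-14-(trimethylsilyl)-15,16-dinorlabd-8-en-13-yn-18,6α-olide | C[Si](C)(C)C#CCCC1=C(C)[C@@H](O)[C@@H]2OC(=O)[C@]3(C)CCC[C@@]1(C)[C@@H]23
F7 | step 9 | tert-butyl 2-[4,6-dimethyl-5-oxo-6-[2-(phenylsulfonyl)prop-2-en-1-yl]cyclohex-3-en-1-yl]propanoate (ring configuration as in 11) | C=C(C[C@]1(C)C(=O)C(C)=CC[C@H]1C(C)C(=O)OC(C)(C)C)S(=O)(=O)c1ccccc1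
F8 | step 9 | silyl dienol ether of F7 | C=C(C[C@]1(C)C(O[Si](C)(C)C(C)(C)C)=C(C)C=C[C@H]1C(C)C(=O)OC(C)(C)C)S(=O)(=O)c1ccccc1
F9 | step 9 | tert-butyl 9-[(tert-butyldimethylsilyl)oxy]-2-(phenylsulfonyl)-11,12,13,14,15,16-hexanorlabda-6,8-dien-18-oate (C2 configuration open) | CC1=C(O[Si](C)(C)C(C)(C)C)[C@@]2(C)CC(S(=O)(=O)c3ccccc3)C[C@@](C)(C(=O)OC(C)(C)C)[C@@H]2C=C1
F10 | step 13 | 7α,8α-dihydroxy-14-(trimethylsilyl)-15,16-dinorlabd-13-yn-18,6α-olide | C[Si](C)(C)C#CCC[C@@H]1[C@@]2(C)CCC[C@@]3(C)C(=O)O[C@@H]([C@@H](O)[C@@]1(C)O)[C@H]23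
F11 | step 13 | 8α-hydroxy-7α-(phenoxythiocarbonyloxy)-14-(trimethylsilyl)-15,16-dinorlabd-13-yn-18,6α-olide | C[Si](C)(C)C#CCC[C@@H]1[C@@]2(C)CCC[C@@]3(C)C(=O)O[C@@H]([C@@H](OC(=S)Oc4ccccc4)[C@@]1(C)O)[C@H]23
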